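## Retrosynthetic overview

1. The two esters go on last, the primary allylic C15-OH before the axial C3-OH. This leads back to ent-labda-7,13E-diene-3,15-diol, whose E-allylic alcohol comes from a terminal alkyne by methylalumination and CH2O.
2. The C17 methyl and the C7=C8 alkene come from an enol triflate, made from a 6-en-8-one. The same hydride step makes the axial C3 alcohol.
3. Ring B comes from the key step, an oxidative one-carbon enlargement of an alkylidenecyclopentane. C10 shifts from C8 to C9, which inserts C9 together with the side chain; base then sets C5 and C9.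
4. The alkylidene hydrindenone comes from a Wittig reaction and 4,4-dimethylation of the (R)-Hajos–Parrish ketone, itself made from 2-methylcyclopentane-1,3-dione and methyl vinyl ketone.
5. Ring order: the five-membered ring is bought, ring A is built by aldol annulation, and the five-membered ring is then enlarged to ring B.

Assumption: labdane numbering is used for the bicyclic compounds. The SMILES is read as the ent-labdane (3S,5S,9R,10S,13E,3'S), with a trans-decalin, the C9 side chain cis to the C10 methyl, and an axial C3 oxygen.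

## Route

Step 1
Reactants: 1 2-methylcyclopentane-1,3-dione; 2 but-3-en-2-one (methyl vinyl ketone)
Product: 3 2-methyl-2-(3-oxobutyl)cyclopentane-1,3-dione
Conditions: H2O, AcOH (cat.), 70 °C
Reagents that add atoms: none
Why: Michael addition of the acidic 1,3-dione to the enone in water gives C-alkylation at C2 and the achiral triketone.

Step 2
Reactants: 3 2-methyl-2-(3-oxobutyl)cyclopentane-1,3-dione
Product: 5 (7aR)-7a-methyl-2,3,7,7a-tetrahydro-1H-indene-1,5(6H)-dione ((R)-Hajos–Parrish ketone), via cis-fused ketol 4 (not isolated)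
Conditions: (R)-proline (3 mol %), DMF, 20 °C; then H2SO4 (cat.), DMF, 95 °C; recrystallise
Reagents that add atoms: none
Why: In the Hajos–Parrish–Eder–Sauer–Wiechert reaction the proline enamine aldol differentiates the two enantiotopic ring carbonyls, (R)-proline gives the (7aR) quaternary centre (C10 of the target), and acid dehydrates the ketol.

Step 3
Reactants: 6 5-iodopent-1-yne
Product: 7 (pent-4-yn-1-yl)triphenylphosphonium iodide
Conditions: PPh3, MeCN, reflux
Reagents that add atoms: triphenylphosphine, c1ccc(cc1)P(c1ccccc1)c1ccccc1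
Why: SN2 quaternisation of PPh3 by a primary iodide.

Step 4
Reactants: 5 (R)-Hajos–Parrish ketone; 7 (pent-4-yn-1-yl)triphenylphosphonium iodide
Product: 9 (1Z,7aS)-7a-methyl-1-(pent-4-yn-1-ylidene)-1,2,3,6,7,7a-hexahydro-5H-inden-5-one, via phosphorus ylide 8 (not isolated)
Conditions: 7 (1.2 equiv), KN(SiMe3)2 (1.15 equiv), THF, 0 °C; then 5, 0 → 40 °C
Reagents that add atoms: none
Why: In this Wittig olefination the non-conjugated cyclopentanone carbonyl is the more electrophilic C=O of the Hajos–Parrish system (the site also chosen by NaBH4) while the vinylogous enone carbonyl reacts more slowly, so about one equivalent of the unstabilised ylide gives the exocyclic alkene; no stereocentre is formed, and the Z/E ratio does not matter because C9 is equilibrated in step 6.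

Step 5
Reactants: 9 alkylidene enone
Product: 10 (1Z,7aS)-4,4,7a-trimethyl-1-(pent-4-yn-1-ylidene)-1,2,4,6,7,7a-hexahydro-5H-inden-5-one
Conditions: KOt-Bu (2.5 equiv), t-BuOH/THF, 20 °C; MeI (5 equiv), 0 → 20 °C
Reagents that add atoms: iodomethane, CI
Why: Deconjugative double α-methylation of the extended potassium dienolate (the classical 4,4-dimethylation of 4-en-3-ones) places both methyl groups at C4 and moves the alkene to C5=C6; the enone is the only carbonyl present, so no other enolate competes, and C10 is untouched.

Step 6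
Reactants: 10 dimethylated alkylidene ketone
Product: 12 (4aR,5S,8aS)-5-(but-3-yn-1-yl)-1,1,4a-trimethyl-3,4,4a,8a-tetrahydronaphthalene-2,6(1H,5H)-dione, via β,γ-unsaturated diketone 11 (not isolated)
Conditions: PhI(OH)OTs (1.1 equiv), MeCN/H2O 9:1, 0 → 20 °C; aq NaHCO3 wash; then DBU (0.3 equiv), toluene, 40 °C
Reagents that add atoms: water, O
Why: Proposed new method: a trivalent-iodine oxidative ring enlargement of a non-benzylic trisubstituted alkylidenecyclopentane, in which PhI(OH)OTs puts its iodine on the less substituted alkene carbon C9 and water adds at C8; in the resulting β-hydroxy-λ3-iodane the very large PhI group lies anti to the bulkiest C8 substituent (the quaternary, allylic C10), so loss of PhI is coupled to a 1,2-shift of C10 from C8 to C9 with retention at C10 (semipinacol) and gives the six-membered 8-ketone 11; DBU then brings the C5=C6 alkene into conjugation and equilibrates C5 and C9 to the trans-decalin with the equatorial side chain; the closest known reaction types are the Wittig/PhI(OH)OTs ring expansion of benzo-fused exocyclic alkenes (aryl shift), the Tl(NO3)3 enlargement of methylenecycloalkanes and the pinacol-type rearrangement of diol monosulfonates, and what is new is the shift of a fully substituted alkyl carbon in an unstrained five-membered ring in the presence of a second alkene, a ketone and a terminal alkyne.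

Step 7
Reactants: 12 trans-fused enedione
Product: 14 (1S,4aS,6S,8aR)-1-(but-3-yn-1-yl)-6-hydroxy-5,5,8a-trimethyl-1,4,4a,5,6,7,8,8a-octahydronaphthalen-2-yl trifluoromethanesulfonate, via dilithium enolate alkoxide 13 (not isolated)
Conditions: LiBH(s-Bu)3 (2.4 equiv), THF, −78 → −40 °C; PhNTf2 (1.3 equiv), −78 → 0 °C; H2O
Reagents that add atoms: N-phenylbis(trifluoromethanesulfonimide), O=S(=O)(N(c1ccccc1)S(=O)(=O)C(F)(F)F)C(F)(F)F
Why: Conjugate reduction of a β-unsubstituted cyclohexenone by a trialkylborohydride gives only the C7=C8 enolate, which is trapped as the enol triflate, while the same bulky hydride attacks the hindered C3 ketone from the equatorial side and sets the axial (3S) alcohol, whose crowded alkoxide is not sulfonylated.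

Step 8
Reactants: 14 hydroxy enol triflate
Product: 15 (2S,4aS,5R,8aS)-5-(but-3-yn-1-yl)-1,1,4a,6-tetramethyl-1,2,3,4,4a,5,8,8a-octahydronaphthalen-2-ol
Conditions: CuI (5 equiv), MeLi (10 equiv), Et2O, 0 °C; then 14, THF, −20 → 0 °C; aq NH4Cl
Reagents that add atoms: methyllithium, [Li]C
Why: Cuprate–vinyl triflate coupling replaces OTf by methyl without moving the alkene; the deprotonated alkyne and alkoxide act only as non-transferable ligands, and no stereocentre is touched.

Step 9
Reactants: 15 bicyclic alkynol
Product: 18 (3S,5S,9R,10S,13E)-labda-7,13-diene-3,15-diol, via alkenylalane 16 (not isolated), via lithium alanate 17 (not isolated)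
Conditions: Me3Al (4 equiv), Cp2ZrCl2 (0.3 equiv), CH2Cl2, 0 → 20 °C; evaporate; hexane/THF, n-BuLi, −78 → 0 °C; (CH2O)n, 20 °C; cold 1 M HCl
Reagents that add atoms: trimethylaluminium, C[Al](C)C; formaldehyde (from paraformaldehyde), C=O
Why: Zirconium-catalysed syn-methylalumination of the terminal alkyne (Negishi carboalumination) puts methyl on C13 and aluminium on C14, and hydroxymethylation of the alanate proceeds with retention to give the 13E alkene; the C3-OH is carried as its aluminium alkoxide and the trisubstituted C7=C8 alkene is inert.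

Step 10
Reactants: 18 diol; 19 (S)-3-methylpentanoic acid
Product: 20 (3S,5S,9R,10S,13E)-3-hydroxylabda-7,13-dien-15-yl (3S)-3-methylpentanoate
Conditions: DCC (1.1 equiv), DMAP (0.1 equiv), CH2Cl2, 0 °C
Reagents that add atoms: none
Why: In this Steglich esterification the primary allylic OH reacts far faster than the axial C3-OH next to the gem-dimethyl carbon, and the acid stereocentre is β to the carbonyl and cannot epimerise.

Step 11
Reactants: 20 monoester; 21 malonic acid
Product: 22 target, (3S,5S,9R,10S,13E)-3-(carboxyacetoxy)labda-7,13-dien-15-yl (3S)-3-methylpentanoate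
Conditions: 21 (3 equiv), DCC (1.5 equiv), MeCN/THF, 0 → 20 °C
Reagents that add atoms: none
Why: Carbodiimide mono-activation of malonic acid gives a very reactive acylating species (O-acylisourea or carboxyketene) that esterifies even tertiary alcohols; the excess diacid stops the reaction at the half ester, and C3 keeps its configuration because the C–O bond is not broken.

## Compound list

1 | 2-methylcyclopentane-1,3-dione | CC1C(=O)CCC1=O | starting material
2 | but-3-en-2-one | C=CC(C)=O | starting material
3 | 2-methyl-2-(3-oxobutyl)cyclopentane-1,3-dione | CC(=O)CCC1(C)C(=O)CCC1=O | intermediate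
4 | (3aR,7aR)-3a-hydroxy-7a-methylhexahydro-1H-indene-1,5(4H)-dione | O=C1CC[C@@]2(O)CC(=O)CC[C@@]12C | intermediate
5 | (7aR)-7a-methyl-2,3,7,7a-tetrahydro-1H-indene-1,5(6H)-dione | O=C1CCC2=CC(=O)CC[C@@]12C | intermediate
6 | 5-iodopent-1-yne | C#CCCCI | starting material
7 | (pent-4-yn-1-yl)triphenylphosphonium iodide | C#CCCC[P+](c1ccccc1)(c1ccccc1)c1ccccc1.[I-] | intermediate
8 | (pent-4-yn-1-ylidene)triphenylphosphorane | C#CCCC=P(c1ccccc1)(c1ccccc1)c1ccccc1 | intermediate
9 | (1Z,7aS)-7a-methyl-1-(pent-4-yn-1-ylidene)-1,2,3,6,7,7a-hexahydro-5H-inden-5-one | C#CCC/C=C1/CCC2=CC(=O)CC[C@@]12C | intermediate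
10 | (1Z,7aS)-4,4,7a-trimethyl-1-(pent-4-yn-1-ylidene)-1,2,4,6,7,7a-hexahydro-5H-inden-5-one | C#CCC/C=C1/CC=C2C(C)(C)C(=O)CC[C@@]12C | intermediate
11 | (4aS)-5-(but-3-yn-1-yl)-1,1,4a-trimethyl-3,4,4a,5-tetrahydronaphthalene-2,6(1H,7H)-dione, epimers at C5 (labdane C9) | C#CCCC1C(=O)CC=C2C(C)(C)C(=O)CC[C@@]12C | intermediate
12 | (4aR,5S,8aS)-5-(but-3-yn-1-yl)-1,1,4a-trimethyl-3,4,4a,8a-tetrahydronaphthalene-2,6(1H,5H)-dione | C#CCC[C@@H]1C(=O)C=C[C@@H]2C(C)(C)C(=O)CC[C@@]12C | intermediate
13 | dilithium C7=C8 enolate / C3 alkoxide derived from 12 | [Li+].[Li+].C#CCC[C@@H]1C([O-])=CC[C@@H]2C(C)(C)[C@@H]([O-])CC[C@@]12C | intermediate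
14 | (1S,4aS,6S,8aR)-1-(but-3-yn-1-yl)-6-hydroxy-5,5,8a-trimethyl-1,4,4a,5,6,7,8,8a-octahydronaphthalen-2-yl trifluoromethanesulfonate | C#CCC[C@@H]1C(OS(=O)(=O)C(F)(F)F)=CC[C@@H]2C(C)(C)[C@@H](O)CC[C@@]12C | intermediate
15 | (2S,4aS,5R,8aS)-5-(but-3-yn-1-yl)-1,1,4a,6-tetramethyl-1,2,3,4,4a,5,8,8a-octahydronaphthalen-2-ol | C#CCC[C@@H]1C(C)=CC[C@@H]2C(C)(C)[C@@H](O)CC[C@@]12C | intermediate
16 | (E)-alkenyl(dimethyl)alane at C14 with the C3 oxygen as its dimethylaluminium alkoxide | C[Al](C)/C=C(\C)CC[C@@H]1C(C)=CC[C@@H]2C(C)(C)[C@@H](O[Al](C)C)CC[C@@]12C | intermediate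
17 | lithium butyl(dimethyl)alkenylalanate derived from 16 | [Li+].CCCC[Al-](C)(C)/C=C(\C)CC[C@@H]1C(C)=CC[C@@H]2C(C)(C)[C@@H](O[Al](C)C)CC[C@@]12C | intermediate
18 | (3S,5S,9R,10S,13E)-labda-7,13-diene-3,15-diol (ent series, axial 3-OH) | OC/C=C(\C)CC[C@@H]1C(C)=CC[C@@H]2C(C)(C)[C@@H](O)CC[C@@]12C | intermediate
19 | (S)-3-methylpentanoic acid | CC[C@H](C)CC(=O)O | starting material
20 | (3S,5S,9R,10S,13E)-3-hydroxylabda-7,13-dien-15-yl (3S)-3-methylpentanoate | CC[C@H](C)CC(=O)OC/C=C(\C)CC[C@@H]1C(C)=CC[C@@H]2C(C)(C)[C@@H](O)CC[C@@]12C | intermediate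
21 | malonic acid | OC(=O)CC(=O)O | starting material
22 | (3S,5S,9R,10S,13E)-3-(carboxyacetoxy)labda-7,13-dien-15-yl (3S)-3-methylpentanoate | CC[C@H](C)CC(=O)OC/C=C(\C)CC[C@@H]1C(C)=CC[C@@H]2C(C)(C)[C@@H](OC(=O)CC(=O)O)CC[C@@]12C | target

## Step count and risks

Total steps: 11. Longest linear sequence: 10 (steps 1, 2, 4–11); step 3 is a side branch.

**Step 6, the proposed new ring enlargement.** The iodane could be captured by water to give a diol instead of rearranging. C7 could migrate in place of C10. The reagent could also attack the C5=C6 alkene. The fallback uses known chemistry, sets out from 10 and comes back at 11. OsO4 (cat.)/NMO dihydroxylates the accessible exocyclic alkene from the face opposite the C10 methyl to give the C8,C9-diol F3. MsCl/pyridine sulfonylates only the secondary C9-OH to give the hydroxy mesylate F4. LiClO4/CaCO3 in THF at 50 °C then triggers the pinacol-type ring expansion of the diol monosulfonate to 11, which is treated with DBU as in step 6.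

**Step 4, site selectivity of the Wittig reaction.** The cyclopentanone carbonyl is flanked by a quaternary carbon, so the ylide may also attack the enone carbonyl. The fallback sets out from 5 and comes back at 9. Ethane-1,2-dithiol and TsOH in AcOH convert only the enone carbonyl, with the C4=C5 alkene kept in place, into the spiro-dithiolane ketone F1. Ylide 8 then has a single carbonyl to react with and gives the alkylidene dithiolane F2. MeI/CaCO3 in aqueous MeCN releases the enone 9.

**Step 7, one-pot 1,4-reduction, C3 reduction and triflation.** Hydride delivery at C6 next to the crowded C5 may lose out to 1,2-reduction at C8. The fallback sets out from 12 and comes back at 15. MeCeCl2 (one equivalent, −78 °C) adds 1,2 to the less hindered enone carbonyl to give the tertiary allylic alcohol F5. Et3SiH/BF3·OEt2 at −78 °C ionises it, and hydride enters at the less hindered C6 terminus of the allyl cation to give the 7-en-3-one F6. LiBH(s-Bu)3 then reduces the C3 ketone from the equatorial side to 15.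

## Further compounds

F1 | step 4 | (7'aR)-7'a-methyl-2',3',7',7'a-tetrahydrospiro[1,3-dithiolane-2,5'-inden]-1'(6'H)-one | O=C1CCC2=CC3(SCCS3)CC[C@@]12C
F2 | step 4 | (Z)-pent-4-yn-1-ylidene derivative of F1 at the former ketone carbon | C#CCC/C=C1/CCC2=CC3(SCCS3)CC[C@@]12C
F3 | step 6 | C8,C9-diol of 10 (both OH on the face opposite the C10 methyl) | C#CCC[C@@H](O)[C@]1(O)CC=C2C(C)(C)C(=O)CC[C@@]12C
F4 | step 6 | C9 methanesulfonate of F3 | C#CCC[C@@H](OS(C)(=O)=O)[C@]1(O)CC=C2C(C)(C)C(=O)CC[C@@]12C
F5 | step 7 | 8-hydroxy-8-methyl-6-en-3-one from 1,2-methyl addition to 12 | C#CCC[C@@H]1[C@](C)(O)C=C[C@@H]2C(C)(C)C(=O)CC[C@@]12C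
F6 | step 7 | 3-ketone corresponding to 15 (8-methyl-7-en-3-one) | C#CCC[C@@H]1C(C)=CC[C@@H]2C(C)(C)C(=O)CC[C@@]12C
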